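The carbocycle of the target (C3a–C4–C5–C6–C6a of the cis-fused cyclopenta[c]isoxazolidine) contains two unfunctionalised methylenes, C5 and C6, that are remote from the three stereocentres. They are treated as the α-carbons of a cyclic sulfone: a Ramberg–Bäcklund ring contraction forges C5–C6 in a transient episulfone and expels SO2, converting a thiane S,S-dioxide into the five-membered ring in one operation. The precursor, a thiopyrano[3,4-c]isoxazolidine dioxide carrying both pyridylalkyl chains, arises from an intramolecular nitrone–(Z)-alkene cycloaddition in which the same sulfur atom is the tether and all three stereocentres are set. Resolution and diimide reduction complete the route.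

Key step: step 10

Remark on the chemistry: 2,2-diethoxyethanethiol (mercaptoacetaldehyde diethyl acetal) is taken as a catalogue reagent. The cycloaddition of step 7 sets only the relative configuration, so the absolute configuration is fixed by a chromatographic resolution in step 8, not by an asymmetric reaction.

Step 1
Reactants: 1 3-methylpyridine; 2 1,8-dibromooctane
Product: 3 3-(9-bromononyl)pyridine
Conditions: LiN(i-Pr)2, THF, −78 °C; then 2 (4 equiv), −78 to 0 °C
Reagents that add atoms: none
Why: Lateral lithiation of the picoline methyl group gives a picolyl anion that displaces one bromide of the excess dibromide by SN2 alkylation, the excess suppressing double alkylation.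

Step 2
Reactants: 3 3-(9-bromononyl)pyridine
Product: 4 triphenyl[9-(pyridin-3-yl)nonyl]phosphonium bromide
Conditions: PPh3 (3 equiv), MeCN, reflux
Reagents that add atoms: triphenylphosphine, c1ccc(cc1)P(c1ccccc1)c1ccccc1
Why: SN2 quaternisation of the phosphine by the primary bromide gives the Wittig salt, the excess of the softer phosphorus nucleophile outcompeting the pyridine nitrogen.

Step 3
Reactants: 5 2,2-diethoxyethanethiol; 6 acrolein
Product: 7 3-[(2,2-diethoxyethyl)sulfanyl]propanal
Conditions: Et3N (5 mol%), CH2Cl2, 0 °C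
Reagents that add atoms: none
Why: Base-catalysed thia-Michael addition, in which the soft thiolate adds 1,4 to the enal and installs the sulfur tether between the future C5 and C6.

Step 4
Reactants: 4 triphenyl[9-(pyridin-3-yl)nonyl]phosphonium bromide; 7 3-[(2,2-diethoxyethyl)sulfanyl]propanal
Product: 9 3-[(9Z)-12-[(2,2-diethoxyethyl)sulfanyl]dodec-9-en-1-yl]pyridine, via phosphonium ylide 8 (not isolated)
Conditions: NaN(SiMe3)2, THF, −78 °C; then 7, −78 to 25 °C
Reagents that add atoms: none
Why: Wittig olefination with a salt-free non-stabilised ylide is kinetically Z-selective, and this (Z)-alkene later fixes the cis relation of H3 and H3a.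

Step 5
Reactants: 1 3-methylpyridine; 10 1,12-dibromododecane
Product: 11 3-(13-bromotridecyl)pyridine
Conditions: LiN(i-Pr)2, THF, −78 °C; then 10 (4 equiv), −78 to 0 °C
Reagents that add atoms: none
Why: The same lateral lithiation and SN2 mono-alkylation as in step 1, here building the thirteen-carbon N-chain.

Step 6
Reactants: 11 3-(13-bromotridecyl)pyridine
Product: 12 N-[13-(pyridin-3-yl)tridecyl]hydroxylamine
Conditions: NH2OH (50% in water, 20 equiv), EtOH, 60 °C
Reagents that add atoms: hydroxylamine, NO
Why: SN2 N-alkylation of the α-effect nucleophile hydroxylamine, whose large excess should stop the reaction at monoalkylation and outrun pyridine quaternisation.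

Step 7
Reactants: 9 3-[(9Z)-12-[(2,2-diethoxyethyl)sulfanyl]dodec-9-en-1-yl]pyridine; 12 N-[13-(pyridin-3-yl)tridecyl]hydroxylamine
Product: 15 rac-(3S,3aS,7aS)-3-[8-(pyridin-3-yl)octyl]-1-[13-(pyridin-3-yl)tridecyl]hexahydro-1H-thiopyrano[3,4-c][1,2]oxazole (racemate), via aldehyde 13 (not isolated), via nitrone 14 (not isolated)
Conditions: pyridinium p-toluenesulfonate (0.2 equiv), THF/H2O, 60 °C; then 12, EtOH, 25 °C; then toluene, 110 °C
Reagents that add atoms: none
Why: Acetal hydrolysis and condensation give the (Z)-nitrone, which undergoes an intramolecular nitrone–alkene 1,3-dipolar cycloaddition through a chair-like six-membered tether (C7a–C3a and O–C3 formed); the short tether should enforce the cis ring fusion and suprafacial addition to the (Z)-alkene places H3 cis to H3a, so the all-cis triad is set in relative terms only.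

Step 8
Reactants: 15 rac-(3S,3aS,7aS)-3-[8-(pyridin-3-yl)octyl]-1-[13-(pyridin-3-yl)tridecyl]hexahydro-1H-thiopyrano[3,4-c][1,2]oxazole
Product: 16 (3S,3aS,7aS)-3-[8-(pyridin-3-yl)octyl]-1-[13-(pyridin-3-yl)tridecyl]hexahydro-1H-thiopyrano[3,4-c][1,2]oxazole
Conditions: preparative HPLC on amylose tris(3,5-dimethylphenylcarbamate), hexane/i-PrOH/Et2NH
Reagents that add atoms: none
Why: Resolution of the racemate on a polysaccharide carbamate phase fixes the absolute configuration of C3, C3a and C7a together, the wanted antipode to be identified by anomalous-dispersion X-ray analysis of sulfone 17 with sulfur as heavy atom.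

Step 9
Reactants: 16 (3S,3aS,7aS)-3-[8-(pyridin-3-yl)octyl]-1-[13-(pyridin-3-yl)tridecyl]hexahydro-1H-thiopyrano[3,4-c][1,2]oxazole
Product: 17 (3S,3aS,7aS)-3-[8-(pyridin-3-yl)octyl]-1-[13-(pyridin-3-yl)tridecyl]hexahydro-1H-thiopyrano[3,4-c][1,2]oxazole 6,6-dioxide
Conditions: KHSO5 (as 2KHSO5·KHSO4·K2SO4, 3 equiv KHSO5), CF3CO2H (4 equiv), MeOH/H2O, 0 to 25 °C
Reagents that add atoms: potassium peroxymonosulfate KHSO5, [K+].[O-]S(=O)(=O)OO
Why: Electrophilic oxygen transfer to sulfur takes the sulfide through the sulfoxide to the sulfone, while both pyridines and the isoxazolidine nitrogen are protonated by CF3CO2H and so shielded from N-oxidation; no stereocentre is touched.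

Step 10
Reactants: 17 (3S,3aS,7aS)-3-[8-(pyridin-3-yl)octyl]-1-[13-(pyridin-3-yl)tridecyl]hexahydro-1H-thiopyrano[3,4-c][1,2]oxazole 6,6-dioxide
Product: 20 (3S,3aS,6aR)-3-[8-(pyridin-3-yl)octyl]-1-[13-(pyridin-3-yl)tridecyl]-3,3a,4,6a-tetrahydro-1H-cyclopenta[c][1,2]oxazole, via α-bromo sulfone 18 (not isolated), via episulfone 19 (not isolated)
Conditions: CBr2F2 (excess), KOH on Al2O3, t-BuOH/CH2Cl2, 0 to 25 °C
Reagents that add atoms: none
Why: Hydroxide generates an α-sulfonyl carbanion of 17 that is brominated by CBr2F2 to give 18; deprotonation at the other α-carbon then displaces bromide in an intramolecular 1,3-substitution that forms the C–C bond between the two α-carbons (C5 and C7 of 17, which become C5 and C6 of 20) and the thiirane S,S-dioxide 19, and cheletropic loss of SO2 leaves the C5=C6 double bond. The closest known reaction type is the Ramberg–Bäcklund reaction in its one-pot halogenative form, which is established for thiane S,S-dioxides giving cyclopentenes. The three-membered episulfone ring is closed by a 3-exo-tet displacement, and through it the five-membered carbocycle C3a–C4–C5–C6–C6a is closed as a net ring contraction of the six-membered sulfone. No stereocentre is created, since C5 and C6 end as sp2 carbons and only a cis alkene can exist in the five-membered ring; C3, C3a and C6a carry no acidic hydrogen (the C6a–H is β to the sulfone) and should pass through unchanged. The step needs halogenation and 1,3-elimination to outrun β-elimination of the isoxazolidine nitrogen from the carbanion next to C6a; this rests on the poor leaving ability of the alkoxyamine nitrogen, the low temperature and the fact that bromination at either α-carbon converges on the same alkene.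

Step 11
Reactants: 20 (3S,3aS,6aR)-3-[8-(pyridin-3-yl)octyl]-1-[13-(pyridin-3-yl)tridecyl]-3,3a,4,6a-tetrahydro-1H-cyclopenta[c][1,2]oxazole
Product: 21 pyrinodemin B, (3S,3aS,6aR)-3-[8-(pyridin-3-yl)octyl]-1-[13-(pyridin-3-yl)tridecyl]hexahydro-1H-cyclopenta[c][1,2]oxazole
Conditions: 2-nitrobenzenesulfonohydrazide (10 equiv), Et3N, CH2Cl2, 25 °C
Reagents that add atoms: none
Why: Diimide released from the sulfonohydrazide transfers H2 syn to the unpolarised cis-disubstituted C5=C6 bond through a concerted six-membered transition state, leaving the N–O bond and the pyridines untouched and creating no stereocentre.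

Compound list
1 | 3-methylpyridine | Cc1cccnc1 | starting material
2 | 1,8-dibromooctane | BrCCCCCCCCBr | starting material
3 | 3-(9-bromononyl)pyridine | BrCCCCCCCCCc1cccnc1 | intermediate
4 | triphenyl[9-(pyridin-3-yl)nonyl]phosphonium bromide | [Br-].c1ccc(cc1)[P+](CCCCCCCCCc1cccnc1)(c1ccccc1)c1ccccc1 | intermediate
5 | 2,2-diethoxyethanethiol | CCOC(CS)OCC | starting material
6 | acrolein (prop-2-enal) | C=CC=O | starting material
7 | 3-[(2,2-diethoxyethyl)sulfanyl]propanal | CCOC(CSCCC=O)OCC | intermediate
8 | triphenyl[9-(pyridin-3-yl)nonylidene]phosphorane (ylide of 4) | c1ccc(cc1)P(=CCCCCCCCCc1cccnc1)(c1ccccc1)c1ccccc1 | intermediate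
9 | 3-[(9Z)-12-[(2,2-diethoxyethyl)sulfanyl]dodec-9-en-1-yl]pyridine | CCOC(CSCC/C=C\CCCCCCCCc1cccnc1)OCC | intermediate
10 | 1,12-dibromododecane | BrCCCCCCCCCCCCBr | starting material
11 | 3-(13-bromotridecyl)pyridine | BrCCCCCCCCCCCCCc1cccnc1 | intermediate
12 | N-[13-(pyridin-3-yl)tridecyl]hydroxylamine | ONCCCCCCCCCCCCCc1cccnc1 | intermediate
13 | {[(3Z)-12-(pyridin-3-yl)dodec-3-en-1-yl]sulfanyl}acetaldehyde | O=CCSCC/C=C\CCCCCCCCc1cccnc1 | intermediate
14 | (Z)-N-[13-(pyridin-3-yl)tridecyl]-2-{[(3Z)-12-(pyridin-3-yl)dodec-3-en-1-yl]sulfanyl}ethanimine N-oxide (nitrone) | [O-]/[N+](CCCCCCCCCCCCCc1cccnc1)=C\CSCC/C=C\CCCCCCCCc1cccnc1 | intermediate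
15 | rac-(3S,3aS,7aS)-3-[8-(pyridin-3-yl)octyl]-1-[13-(pyridin-3-yl)tridecyl]hexahydro-1H-thiopyrano[3,4-c][1,2]oxazole (racemate, both enantiomers written) | c1cncc(CCCCCCCCCCCCCN2O[C@@H](CCCCCCCCc3cccnc3)[C@H]3CCSC[C@H]32)c1.c1cncc(CCCCCCCCCCCCCN2O[C@H](CCCCCCCCc3cccnc3)[C@@H]3CCSC[C@@H]32)c1 | intermediate
16 | (3S,3aS,7aS)-3-[8-(pyridin-3-yl)octyl]-1-[13-(pyridin-3-yl)tridecyl]hexahydro-1H-thiopyrano[3,4-c][1,2]oxazole | c1cncc(CCCCCCCCCCCCCN2O[C@@H](CCCCCCCCc3cccnc3)[C@H]3CCSC[C@H]32)c1 | intermediate
17 | (3S,3aS,7aS)-3-[8-(pyridin-3-yl)octyl]-1-[13-(pyridin-3-yl)tridecyl]hexahydro-1H-thiopyrano[3,4-c][1,2]oxazole 6,6-dioxide | c1cncc(CCCCCCCCCCCCCN2O[C@@H](CCCCCCCCc3cccnc3)[C@H]3CCS(=O)(=O)C[C@H]32)c1 | intermediate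
18 | (3S,3aS,7aS)-7-bromo derivative of 17 (C7 epimers; the 5-bromo regioisomer would converge) | c1cncc(CCCCCCCCCCCCCN2O[C@@H](CCCCCCCCc3cccnc3)[C@H]3CCS(=O)(=O)C(Br)[C@H]32)c1 | intermediate
19 | episulfone: 5,6-epithio-(3S,3aS,6aS)-3-[8-(pyridin-3-yl)octyl]-1-[13-(pyridin-3-yl)tridecyl]hexahydro-1H-cyclopenta[c][1,2]oxazole S,S-dioxide | c1cncc(CCCCCCCCCCCCCN2O[C@@H](CCCCCCCCc3cccnc3)[C@H]3CC4C([C@H]32)S4(=O)=O)c1 | intermediate
20 | (3S,3aS,6aR)-3-[8-(pyridin-3-yl)octyl]-1-[13-(pyridin-3-yl)tridecyl]-3,3a,4,6a-tetrahydro-1H-cyclopenta[c][1,2]oxazole | c1cncc(CCCCCCCCCCCCCN2O[C@@H](CCCCCCCCc3cccnc3)[C@H]3CC=C[C@H]32)c1 | intermediate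
21 | pyrinodemin B, (3S,3aS,6aR)-3-[8-(pyridin-3-yl)octyl]-1-[13-(pyridin-3-yl)tridecyl]hexahydro-1H-cyclopenta[c][1,2]oxazole | c1cncc(CCCCCCCCCCCCCN2O[C@@H](CCCCCCCCc3cccnc3)[C@H]3CCC[C@H]32)c1 | target

Total step count: 11 steps. Longest linear sequence: 8 steps (steps 1, 2, 4, 7, 8, 9, 10, 11).

Steps most likely to fail

Step 10 (ring contraction). Under hydroxide the carbanion next to C6a may expel the isoxazolidine nitrogen (E1cB ring opening), or the carbene released from CBr2F2 may be intercepted by the pyridines or the new alkene, so that halogenation and contraction stall. The fallback separates the two events and avoids hydroxide and any carbene source. It sets out from sulfone 17: kinetic deprotonation with LiN(SiMe3)2 in THF at −78 °C and quenching with C2Cl6 should give the isolated α-chloro sulfone, (3S,3aS,7aS)-7-chloro-3-[8-(pyridin-3-yl)octyl]-1-[13-(pyridin-3-yl)tridecyl]hexahydro-1H-thiopyrano[3,4-c][1,2]oxazole 6,6-dioxide F1. One equivalent of KOC(CH3)3 in THF at −78 to 0 °C then removes the proton at the other α-carbon (C5, which has no β-leaving group) and brings about the 1,3-elimination and loss of SO2, returning to the route at 20.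

Step 7 (cycloaddition). Closure of a six-membered tether is slower than the usual five-membered case, and trans-fused or bridged cycloaddition modes or nitrone decomposition may compete. The fallback builds the same bicycle by conjugate addition and ionic hydrogenation instead of a cycloaddition. It sets out from bromide 3 and hydroxylamine 12 and comes back at 15. Bromide 3 is oxidised with trimethylamine N-oxide in DMSO to 9-(pyridin-3-yl)nonanal F2. Commercial tetrahydro-4H-thiopyran-4-one is converted with LiN(i-Pr)2 and N-phenylbis(trifluoromethanesulfonimide) into 3,6-dihydro-2H-thiopyran-4-yl trifluoromethanesulfonate F3. Nozaki–Hiyama–Kishi coupling of F3 with F2 (CrCl2, catalytic NiCl2, DMF) should give 1-(3,6-dihydro-2H-thiopyran-4-yl)-9-(pyridin-3-yl)nonan-1-ol F4, which MnO2 oxidises to the enone 1-(3,6-dihydro-2H-thiopyran-4-yl)-9-(pyridin-3-yl)nonan-1-one F5. Hydroxylamine 12 adds through nitrogen to the ring CH of F5 and closes through oxygen onto the ketone to give the cis-fused hemiketal, 3-[8-(pyridin-3-yl)octyl]-1-[13-(pyridin-3-yl)tridecyl]hexahydro-1H-thiopyrano[3,4-c][1,2]oxazol-3-ol F6. Et3SiH and CF3CO2H in CH2Cl2 at −20 °C should reduce the derived oxocarbenium ion from the convex face, placing H3 cis to H3a and giving racemic 15.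

Step 9 (sulfur oxidation). If protonation is incomplete, the pyridines or the isoxazolidine nitrogen may be oxidised alongside sulfur, the latter leading to ring opening. The fallback uses two oxidants that do not attack nitrogen and passes through an isolated sulfoxide. It sets out from 16: NaIO4 in MeOH/H2O at 0 °C should give the sulfoxide, (3S,3aS,7aS)-3-[8-(pyridin-3-yl)octyl]-1-[13-(pyridin-3-yl)tridecyl]hexahydro-1H-thiopyrano[3,4-c][1,2]oxazole 6-oxide F7, as a mixture of sulfur epimers. Catalytic OsO4 with N-methylmorpholine N-oxide in acetone/H2O then takes F7 to the sulfone, returning at 17.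

Further compounds
F1 | step 10 | (3S,3aS,7aS)-7-chloro-3-[8-(pyridin-3-yl)octyl]-1-[13-(pyridin-3-yl)tridecyl]hexahydro-1H-thiopyrano[3,4-c][1,2]oxazole 6,6-dioxide (C7 epimers) | c1cncc(CCCCCCCCCCCCCN2O[C@@H](CCCCCCCCc3cccnc3)[C@H]3CCS(=O)(=O)C(Cl)[C@H]32)c1
F2 | step 7 | 9-(pyridin-3-yl)nonanal | O=CCCCCCCCCc1cccnc1
F3 | step 7 | 3,6-dihydro-2H-thiopyran-4-yl trifluoromethanesulfonate | O=S(=O)(OC1=CCSCC1)C(F)(F)F
F4 | step 7 | 1-(3,6-dihydro-2H-thiopyran-4-yl)-9-(pyridin-3-yl)nonan-1-ol (racemic) | OC(CCCCCCCCc1cccnc1)C1=CCSCC1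
F5 | step 7 | 1-(3,6-dihydro-2H-thiopyran-4-yl)-9-(pyridin-3-yl)nonan-1-one | O=C(CCCCCCCCc1cccnc1)C1=CCSCC1
F6 | step 7 | cis-fused 3-[8-(pyridin-3-yl)octyl]-1-[13-(pyridin-3-yl)tridecyl]hexahydro-1H-thiopyrano[3,4-c][1,2]oxazol-3-ol (racemic, C3 epimers, one enantiomer written) | c1cncc(CCCCCCCCCCCCCN2OC(O)(CCCCCCCCc3cccnc3)[C@H]3CCSC[C@H]32)c1
F7 | step 9 | (3S,3aS,7aS)-3-[8-(pyridin-3-yl)octyl]-1-[13-(pyridin-3-yl)tridecyl]hexahydro-1H-thiopyrano[3,4-c][1,2]oxazole 6-oxide (sulfur epimers) | c1cncc(CCCCCCCCCCCCCN2O[C@@H](CCCCCCCCc3cccnc3)[C@H]3CCS(=O)C[C@H]32)c1
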